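**Retrosynthetic overview**
1. Target 25 ← epoxidation of the (9Z)-olefin of macrocycle 24 (ring 3, the oxirane, is formed last).
2. Ten-membered carbocycle (ring 2) ← ring-closing metathesis joining a methallyl and an allyl terminus (C9=C10).
3. C5–C6 bond, C5 carbinol and the exo-methylene enone ← Morita–Baylis–Hillman reaction of aldehyde 14 with hexa-1,5-dien-3-one; the angelate is then put on by Yamaguchi esterification.
4. C3a–C4 bond and the trans α-methylene lactone ← zinc Barbier reaction of bromobutenolide 8 with 2,2-dimethoxyacetaldehyde.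
5. Butenolide 8 (ring 1, formed first) ← metathesis of a 2-(bromomethyl)acrylate of alcohol 4 ← chiral phosphoric acid-catalysed methallylboration of cinnamaldehyde (first stereocenter).

Assumption: chiral catalysts are not counted as starting materials; locants in the comments are those of the final cyclodeca[b]furan skeleton (O1, C2 lactone C=O, C3, C3a, C4 carbinol, C5 angelate carbon, C6, C7 ketone, C8, C9, C10 methyl-bearing carbon, C11, C11a).

**Step 1**
Reactants: 1 (2E)-3-phenylprop-2-enal (cinnamaldehyde); 2 4,4,5,5-tetramethyl-2-(2-methylprop-2-en-1-yl)-1,3,2-dioxaborolane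
Product: 4 (1E,3R)-5-methyl-1-phenylhexa-1,5-dien-3-ol, via pinacol borate 3 (not isolated)
Conditions: (R)-TRIP [(R)-3,3'-bis(2,4,6-triisopropylphenyl)-1,1'-binaphthyl-2,2'-diyl hydrogen phosphate] (5 mol%), toluene, −30 °C; aq. work-up
Reagents that add atoms: none
Why: Chiral phosphoric acid-catalysed allylboration (Antilla type): the acid activates the boronate in a closed six-membered chair transition state, and the (R)-catalyst, the enantiomer that gives (R)-homoallylic alcohols from aryl and α,β-unsaturated aldehydes, directs 1,2-addition to the Re face, setting the future C11a as (R).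

**Step 2**
Reactants: 4 (1E,3R)-5-methyl-1-phenylhexa-1,5-dien-3-ol; 5 2-(bromomethyl)prop-2-enoic acid
Product: 7 (1E,3R)-5-methyl-1-phenylhexa-1,5-dien-3-yl 2-(bromomethyl)prop-2-enoate, via O-acylisourea 6 (not isolated)
Conditions: DIC, DMAP (5 mol%), CH2Cl2, 0 °C
Reagents that add atoms: none
Why: Steglich esterification acylates the secondary alcohol at oxygen, so the C–O stereocenter is untouched and the allylic bromide survives at 0 °C.

**Step 3**
Reactants: 7 (1E,3R)-5-methyl-1-phenylhexa-1,5-dien-3-yl 2-(bromomethyl)prop-2-enoate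
Product: 8 (5R)-3-(bromomethyl)-5-(2-methylprop-2-en-1-yl)furan-2(5H)-one
Conditions: second-generation Grubbs catalyst RuCl2(=CHPh)(H2IMes)(PCy3) (5 mol%), CH2Cl2, 40 °C
Reagents that add atoms: none
Why: Ring-closing metathesis between the styrenyl and acrylate olefins closes the only unstrained ring available (the butenolide, ring 1) with loss of styrene; the methallyl group and the (R) center are not involved.

**Step 4**
Reactants: 8 (5R)-3-(bromomethyl)-5-(2-methylprop-2-en-1-yl)furan-2(5H)-one; 9 2,2-dimethoxyacetaldehyde (60 wt% in water)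
Product: 11 (4R,5R)-4-[(1R)-1-hydroxy-2,2-dimethoxyethyl]-3-methylidene-5-(2-methylprop-2-en-1-yl)oxolan-2-one, via allylzinc bromide 10 (not isolated)
Conditions: Zn dust, THF/sat. aq. NH4Cl, 0 °C to rt
Reagents that add atoms: none
Why: Zinc Barbier allylation: the allylzinc reacts at the ring γ-carbon (SE2′) through a closed chair transition state on the face anti to the methallyl group (trans lactone, C3a), and the ring-fixed E-type allyl geometry gives the anti carbinol (C4 R) while regenerating the exo-methylene lactone.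

**Step 5**
Reactants: 11 (4R,5R)-4-[(1R)-1-hydroxy-2,2-dimethoxyethyl]-3-methylidene-5-(2-methylprop-2-en-1-yl)oxolan-2-one
Product: 14 (2R)-2-[(2R,3S)-4-methylidene-2-(2-methylprop-2-en-1-yl)-5-oxooxolan-3-yl]-2-(triethylsilyloxy)acetaldehyde, via silyl ether acetal 12 (not isolated), via collidinium salt 13 (not isolated)
Conditions: TESOTf (3.5 equiv), 2,4,6-collidine (5 equiv), CH2Cl2, 0 °C; then H2O
Reagents that add atoms: triethylsilyl trifluoromethanesulfonate CC[Si](CC)(CC)OS(=O)(=O)C(F)(F)F; water O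
Why: One-pot silylation and Fujioka-type acetal cleavage: TESOTf silylates the hydroxyl and, with collidine, turns the dimethyl acetal into a collidinium N,O-acetal that water hydrolyses to the aldehyde without acid, so the silyl ether, the lactone and the α-stereocenter are preserved.

**Step 6**
Reactants: 15 3-chloropropanoyl chloride; 16 trimethyl(prop-2-en-1-yl)silane
Product: 17 1-chlorohex-5-en-3-one
Conditions: AlCl3 (1.1 equiv), CH2Cl2, −78 °C
Reagents that add atoms: none
Why: Lewis acid-promoted acylation of an allylsilane (Sakurai-type SE2′ attack on the activated acid chloride) gives the β,γ-unsaturated chloro ketone; no stereocenter is formed.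

**Step 7**
Reactants: 14 (2R)-2-[(2R,3S)-4-methylidene-2-(2-methylprop-2-en-1-yl)-5-oxooxolan-3-yl]-2-(triethylsilyloxy)acetaldehyde; 17 1-chlorohex-5-en-3-one
Product: 19 (4S,5R)-4-[(1R,2S)-2-hydroxy-3-methylidene-4-oxo-1-(triethylsilyloxy)hept-6-en-1-yl]-3-methylidene-5-(2-methylprop-2-en-1-yl)oxolan-2-one, via hexa-1,5-dien-3-one 18 (not isolated)
Conditions: 17 (3 equiv), iPr2NEt (3 equiv), β-isocupreidine (20 mol%), THF/DMF, −30 °C
Reagents that add atoms: none
Why: Proposed new method: a slow-release Morita–Baylis–Hillman reaction in which iPr2NEt unmasks the base-labile skipped dienone 18 from the β-chloro ketone only as it is consumed (limiting Rauhut–Currier dimerisation and isomerisation to the conjugated dienone); the quinuclidine nitrogen of β-isocupreidine adds to the vinyl ketone, the ammonium enolate attacks the α-silyloxy aldehyde in the polar Felkin–Anh sense (C–OSiEt3 anti to the nucleophile) while the catalyst phenol hydrogen-bonds the developing alkoxide and relays the proton for E1cB release of the catalyst, so substrate bias and the catalyst's usual sense of induction are expected to be matched and set C5 as (S); the closest known reaction type is the DABCO- or β-isocupreidine-catalysed MBH reaction of methyl vinyl ketone or hexafluoroisopropyl acrylate with simple and α-alkoxy aldehydes.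

**Step 8**
Reactants: 19 (4S,5R)-4-[(1R,2S)-2-hydroxy-3-methylidene-4-oxo-1-(triethylsilyloxy)hept-6-en-1-yl]-3-methylidene-5-(2-methylprop-2-en-1-yl)oxolan-2-one; 20 (2Z)-2-methylbut-2-enoic acid (angelic acid)
Product: 22 (1R,2S)-3-methylidene-1-[(2R,3S)-4-methylidene-2-(2-methylprop-2-en-1-yl)-5-oxooxolan-3-yl]-4-oxo-1-(triethylsilyloxy)hept-6-en-2-yl (2Z)-2-methylbut-2-enoate, via mixed anhydride 21 (not isolated)
Conditions: 20, 2,4,6-trichlorobenzoyl chloride, Et3N, toluene, rt; then 19, 60 °C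
Reagents that add atoms: none
Why: Yamaguchi esterification: the mixed anhydride acylates the hindered allylic alcohol at oxygen (retention at C5), and this activation is the one known to transfer the angeloyl group without Z-to-E isomerisation to the tiglate.

**Step 9**
Reactants: 22 (1R,2S)-3-methylidene-1-[(2R,3S)-4-methylidene-2-(2-methylprop-2-en-1-yl)-5-oxooxolan-3-yl]-4-oxo-1-(triethylsilyloxy)hept-6-en-2-yl (2Z)-2-methylbut-2-enoate
Product: 23 (3aS,4R,5S,9Z,11aR)-10-methyl-3,6-dimethylidene-2,7-dioxo-4-(triethylsilyloxy)-2,3,3a,4,5,6,7,8,11,11a-decahydrocyclodeca[b]furan-5-yl (2Z)-2-methylbut-2-enoate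
Conditions: second-generation Hoveyda–Grubbs catalyst RuCl2(=CH-C6H4-2-OiPr)(H2IMes) (15 mol%, in portions), 1,4-benzoquinone (30 mol%), toluene (1 mM), 80 °C
Reagents that add atoms: none
Why: Ring-closing metathesis: the catalyst loads on the monosubstituted allyl terminus and closes onto the electron-rich methallyl olefin (the exo-methylene lactone, exo-methylene enone and angelate olefins are electron-poor and poor partners), and the ten-membered ring (ring 2) forms as the less strained (Z)-trisubstituted olefin; benzoquinone suppresses ruthenium hydride isomerisation of the skipped enone.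

**Step 10**
Reactants: 23 (3aS,4R,5S,9Z,11aR)-10-methyl-3,6-dimethylidene-2,7-dioxo-4-(triethylsilyloxy)-2,3,3a,4,5,6,7,8,11,11a-decahydrocyclodeca[b]furan-5-yl (2Z)-2-methylbut-2-enoate
Product: 24 (3aR,4R,5S,9Z,11aR)-4-hydroxy-10-methyl-3,6-dimethylidene-2,7-dioxo-2,3,3a,4,5,6,7,8,11,11a-decahydrocyclodeca[b]furan-5-yl (2Z)-2-methylbut-2-enoate
Conditions: HF·pyridine, THF/pyridine, 0 °C
Reagents that add atoms: none
Why: Buffered HF cleaves the triethylsilyl ether (Si–F bond formation) at 0 °C; it is done before the acid-labile epoxide exists and under conditions too mild for acyl migration or lactone opening.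

**Step 11**
Reactants: 24 (3aR,4R,5S,9Z,11aR)-4-hydroxy-10-methyl-3,6-dimethylidene-2,7-dioxo-2,3,3a,4,5,6,7,8,11,11a-decahydrocyclodeca[b]furan-5-yl (2Z)-2-methylbut-2-enoate
Product: 25 (3aR,4R,5S,9S,10R,11aR)-9,10-epoxy-4-hydroxy-10-methyl-3,6-dimethylidene-2,7-dioxododecahydrocyclodeca[b]furan-5-yl (2Z)-2-methylbut-2-enoate (target, CNP0348992.4)
Conditions: mCPBA (1.1 equiv), NaHCO3, CH2Cl2, 0 °C
Reagents that add atoms: 3-chloroperoxybenzoic acid OOC(=O)c1cccc(Cl)c1
Why: Prilezhaev epoxidation: the peracid reacts only with the electron-rich trisubstituted olefin (all other olefins are conjugated to carbonyls), adds syn so the cis geometry is kept, and is expected to attack the outer face of the (Z)-cyclodecene, anti to the lactone C–O bond at C11a, setting C9 (S) and C10 (R) under substrate control.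

**Compound list**
1 | (2E)-3-phenylprop-2-enal (cinnamaldehyde) | O=C/C=C/c1ccccc1 | starting material
2 | 4,4,5,5-tetramethyl-2-(2-methylprop-2-en-1-yl)-1,3,2-dioxaborolane | CC(=C)CB1OC(C)(C)C(C)(C)O1 | starting material
3 | 2-{[(1E,3R)-5-methyl-1-phenylhexa-1,5-dien-3-yl]oxy}-4,4,5,5-tetramethyl-1,3,2-dioxaborolane (pinacol borate of 4) | CC1(C)OB(O[C@@H](/C=C/c2ccccc2)CC(C)=C)OC1(C)C | intermediate
4 | (1E,3R)-5-methyl-1-phenylhexa-1,5-dien-3-ol | O[C@@H](/C=C/c1ccccc1)CC(C)=C | intermediate
5 | 2-(bromomethyl)prop-2-enoic acid | C=C(CBr)C(=O)O | starting material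
6 | O-acylisourea from 5 and N,N'-diisopropylcarbodiimide | C=C(CBr)C(=O)OC(=NC(C)C)NC(C)C | intermediate
7 | (1E,3R)-5-methyl-1-phenylhexa-1,5-dien-3-yl 2-(bromomethyl)prop-2-enoate | C=C(CBr)C(=O)O[C@@H](/C=C/c1ccccc1)CC(C)=C | intermediate
8 | (5R)-3-(bromomethyl)-5-(2-methylprop-2-en-1-yl)furan-2(5H)-one | BrCC1=C[C@@H](CC(C)=C)OC1=O | intermediate
9 | 2,2-dimethoxyacetaldehyde | COC(OC)C=O | starting material
10 | {[(5R)-5-(2-methylprop-2-en-1-yl)-2-oxo-2,5-dihydrofuran-3-yl]methyl}zinc bromide | Br[Zn]CC1=C[C@@H](CC(C)=C)OC1=O | intermediate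
11 | (4R,5R)-4-[(1R)-1-hydroxy-2,2-dimethoxyethyl]-3-methylidene-5-(2-methylprop-2-en-1-yl)oxolan-2-one | C=C1C(=O)O[C@H](CC(C)=C)[C@H]1[C@@H](O)C(OC)OC | intermediate
12 | (4S,5R)-4-[(1R)-2,2-dimethoxy-1-(triethylsilyloxy)ethyl]-3-methylidene-5-(2-methylprop-2-en-1-yl)oxolan-2-one | C=C1C(=O)O[C@H](CC(C)=C)[C@H]1[C@@H](O[Si](CC)(CC)CC)C(OC)OC | intermediate
13 | 1-{(2R)-1-methoxy-2-[(2R,3S)-4-methylidene-2-(2-methylprop-2-en-1-yl)-5-oxooxolan-3-yl]-2-(triethylsilyloxy)ethyl}-2,4,6-trimethylpyridin-1-ium trifluoromethanesulfonate (both C1 epimers) | C=C1C(=O)O[C@H](CC(C)=C)[C@H]1[C@@H](O[Si](CC)(CC)CC)C(OC)[n+]2c(C)cc(C)cc2C.[O-]S(=O)(=O)C(F)(F)F | intermediate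
14 | (2R)-2-[(2R,3S)-4-methylidene-2-(2-methylprop-2-en-1-yl)-5-oxooxolan-3-yl]-2-(triethylsilyloxy)acetaldehyde | C=C1C(=O)O[C@H](CC(C)=C)[C@H]1[C@@H](O[Si](CC)(CC)CC)C=O | intermediate
15 | 3-chloropropanoyl chloride | O=C(Cl)CCCl | starting material
16 | trimethyl(prop-2-en-1-yl)silane (allyltrimethylsilane) | C=CC[Si](C)(C)C | starting material
17 | 1-chlorohex-5-en-3-one | O=C(CCCl)CC=C | intermediate
18 | hexa-1,5-dien-3-one | C=CC(=O)CC=C | intermediate
19 | (4S,5R)-4-[(1R,2S)-2-hydroxy-3-methylidene-4-oxo-1-(triethylsilyloxy)hept-6-en-1-yl]-3-methylidene-5-(2-methylprop-2-en-1-yl)oxolan-2-one | C=C1C(=O)O[C@H](CC(C)=C)[C@H]1[C@@H](O[Si](CC)(CC)CC)[C@@H](O)C(=C)C(=O)CC=C | intermediate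
20 | (2Z)-2-methylbut-2-enoic acid (angelic acid) | C/C=C(/C)C(=O)O | starting material
21 | (2Z)-2-methylbut-2-enoic 2,4,6-trichlorobenzoic anhydride | C/C=C(/C)C(=O)OC(=O)c1c(Cl)cc(Cl)cc1Cl | intermediate
22 | (1R,2S)-3-methylidene-1-[(2R,3S)-4-methylidene-2-(2-methylprop-2-en-1-yl)-5-oxooxolan-3-yl]-4-oxo-1-(triethylsilyloxy)hept-6-en-2-yl (2Z)-2-methylbut-2-enoate | C=C1C(=O)O[C@H](CC(C)=C)[C@H]1[C@@H](O[Si](CC)(CC)CC)[C@@H](OC(=O)/C(C)=C\C)C(=C)C(=O)CC=C | intermediate
23 | (3aS,4R,5S,9Z,11aR)-10-methyl-3,6-dimethylidene-2,7-dioxo-4-(triethylsilyloxy)-2,3,3a,4,5,6,7,8,11,11a-decahydrocyclodeca[b]furan-5-yl (2Z)-2-methylbut-2-enoate | C=C1C(=O)O[C@@H]2C/C(C)=C\CC(=O)C(=C)[C@H](OC(=O)/C(C)=C\C)[C@H](O[Si](CC)(CC)CC)[C@@H]12 | intermediate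
24 | (3aR,4R,5S,9Z,11aR)-4-hydroxy-10-methyl-3,6-dimethylidene-2,7-dioxo-2,3,3a,4,5,6,7,8,11,11a-decahydrocyclodeca[b]furan-5-yl (2Z)-2-methylbut-2-enoate | C=C1C(=O)O[C@@H]2C/C(C)=C\CC(=O)C(=C)[C@H](OC(=O)/C(C)=C\C)[C@H](O)[C@@H]12 | intermediate
25 | (3aR,4R,5S,9S,10R,11aR)-9,10-epoxy-4-hydroxy-10-methyl-3,6-dimethylidene-2,7-dioxododecahydrocyclodeca[b]furan-5-yl (2Z)-2-methylbut-2-enoate | C=C1C(=O)O[C@@H]2C[C@@]3(C)O[C@H]3CC(=O)C(=C)[C@H](OC(=O)/C(C)=C\C)[C@H](O)[C@@H]12 | target

**Step count and risks**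
Total step count: 11. Longest linear sequence: 10 (steps 1 to 5 and 7 to 11); step 6 is a one-step side branch.

The three steps most likely to fail are steps 7, 9 and 11.

Step 7 (the proposed slow-release MBH reaction) may suffer from slow turnover with the hindered aldehyde, isomerisation of the skipped dienone, or addition of the amine catalyst to the methylene lactone. The fallback is the known stoichiometric iodo-aldol route and sets out from 14. Enone 18 is first made separately from 17 with Et3N and used as a cold CH2Cl2 solution. With Et2AlI in CH2Cl2 at −78 °C, iodide adds 1,4 to 18 and the aluminium enolate adds to 14 in the Felkin sense, giving the β-iodo aldol (4S,5R)-4-[(1R,2S)-2-hydroxy-3-(iodomethyl)-4-oxo-1-(triethylsilyloxy)hept-6-en-1-yl]-3-methylidene-5-(2-methylprop-2-en-1-yl)oxolan-2-one F1 as a mixture of C3 epimers. Elimination of HI with Et3N at 0 °C then comes back to the route at 19.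

Step 9 (macrocyclic metathesis to a trisubstituted olefin) may fail through competing closure onto the lactone methylene, isomerisation of the allyl ketone, or strain of the cross-conjugated enone. The fallback sets out from 22 and closes the ring at the alcohol oxidation level. Luche reduction (NaBH4, CeCl3·7H2O, MeOH, −78 °C) gives the carbinols (1R,2S)-4-hydroxy-3-methylidene-1-[(2R,3S)-4-methylidene-2-(2-methylprop-2-en-1-yl)-5-oxooxolan-3-yl]-1-(triethylsilyloxy)hept-6-en-2-yl (2Z)-2-methylbut-2-enoate F2 (C4 epimers). Metathesis under the step 9 conditions gives the macrocyclic alcohol (3aS,4R,5S,9Z,11aR)-7-hydroxy-10-methyl-3,6-dimethylidene-2-oxo-4-(triethylsilyloxy)-2,3,3a,4,5,6,7,8,11,11a-decahydrocyclodeca[b]furan-5-yl (2Z)-2-methylbut-2-enoate F3 (C7 epimers). Dess–Martin periodinane with NaHCO3 then comes back to the route at 23.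

Step 11 is the least certain stereochemically, because the facial selectivity of the epoxidation rests on the ring conformation alone. If the peracid attacks the wrong face, the fallback sets out from 24 and delivers the oxygen to the opposite face in two steps. NBS in THF/H2O at 0 °C forms the bromonium ion on the exposed face and water opens it anti at the tertiary carbon, giving the bromohydrin (3aR,4R,5S,9R,10R,11aR)-9-bromo-4,10-dihydroxy-10-methyl-3,6-dimethylidene-2,7-dioxododecahydrocyclodeca[b]furan-5-yl (2Z)-2-methylbut-2-enoate F4. Ag2O in CH2Cl2 closes the oxirane with inversion at C9 without base (the β-bromo ketone would eliminate under basic conditions) and comes back to the route at 25.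

**Further compounds**
F1 | step 7 | (4S,5R)-4-[(1R,2S)-2-hydroxy-3-(iodomethyl)-4-oxo-1-(triethylsilyloxy)hept-6-en-1-yl]-3-methylidene-5-(2-methylprop-2-en-1-yl)oxolan-2-one (C3 epimers) | C=C1C(=O)O[C@H](CC(C)=C)[C@H]1[C@@H](O[Si](CC)(CC)CC)[C@@H](O)C(CI)C(=O)CC=C
F2 | step 9 | (1R,2S)-4-hydroxy-3-methylidene-1-[(2R,3S)-4-methylidene-2-(2-methylprop-2-en-1-yl)-5-oxooxolan-3-yl]-1-(triethylsilyloxy)hept-6-en-2-yl (2Z)-2-methylbut-2-enoate (C4 epimers) | C=C1C(=O)O[C@H](CC(C)=C)[C@H]1[C@@H](O[Si](CC)(CC)CC)[C@@H](OC(=O)/C(C)=C\C)C(=C)C(O)CC=C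
F3 | step 9 | (3aS,4R,5S,9Z,11aR)-7-hydroxy-10-methyl-3,6-dimethylidene-2-oxo-4-(triethylsilyloxy)-2,3,3a,4,5,6,7,8,11,11a-decahydrocyclodeca[b]furan-5-yl (2Z)-2-methylbut-2-enoate (C7 epimers) | C=C1C(=O)O[C@@H]2C/C(C)=C\CC(O)C(=C)[C@H](OC(=O)/C(C)=C\C)[C@H](O[Si](CC)(CC)CC)[C@@H]12
F4 | step 11 | (3aR,4R,5S,9R,10R,11aR)-9-bromo-4,10-dihydroxy-10-methyl-3,6-dimethylidene-2,7-dioxododecahydrocyclodeca[b]furan-5-yl (2Z)-2-methylbut-2-enoate | C=C1C(=O)O[C@@H]2C[C@@](C)(O)[C@H](Br)CC(=O)C(=C)[C@H](OC(=O)/C(C)=C\C)[C@H](O)[C@@H]12
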